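Atom labels used below: ring A carbons a1 (methyl), a2 (chlorine), a3 (C=O), a4 (chain), a5 (OH), a6 (C=O); chain carbons C1' (on a4) to C5' (on B3); ring B carbons B1 (C=O), B2, B3 (quaternary), B4, B5, B6.

## Structural features

The target has two six-membered carbocycles joined by a five-carbon chain. Ring A is a fully substituted 2-hydroxy-1,4-benzoquinone whose a4 carbon carries C1'; ring B is a cyclohexanone whose quaternary carbon B3 carries C5'. The chain contains an (E)-trisubstituted alkene C2'=C3' (methyl on C3') and a secondary allylic carbinol C4' (S), which lies 1,3 to B3. Ring B has three contiguous stereocentres, B2 (R), B3 (S) and B4 (S): the B2 and B3 methyls are cis, and the B4 methyl is trans to the B3 methyl and therefore cis to the C5' chain. The fragile groups are the hydroxyquinone (an acidic, redox-active vinylogous acid whose a2–Cl bond is a vinylogous acid chloride), the C4' allylic alcohol (ionisable, and placed so that its oxygen can reach B2), and B2, which is alpha to the ketone and can epimerise in acid or base. The real difficulty is B3: an all-carbon quaternary centre between two methyl-bearing methines, with its larger substituent on the face that a reagent approaching from outside avoids; B2 adds to it, because its hydrogen must also arrive on the chain face. The key step exploits the fact that C5' on B3 stands 1,3 to the B1 oxygen while its neighbour C4' is oxygenated: shifting the B1 oxygen onto C4' in thought gives the array B3=B2–B1–O–C4'(=C5'H2), an allyl vinyl ether, so the B3–C5' bond can be made by a [3,3] shift in which a B1–O bond cis to the B4 methyl dictates the face.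

## Logic of the disconnections

24 ⇒ 23. The a6–O bond and the quinone oxidation level are removed. Ring A as a quinone is the most fragile part and belongs at the end, and a6 is the only open position of 23, para to the a3 hydroxyl, so the oxidation has one possible outcome. The gain is that ring A becomes a chlororesorcinol with the oxygen pattern of 1; no third ring oxygen has to be carried, and no alkoxyquinone has to be hydrolysed beside the a2 chloride. A permethylated ring A (three methyl ethers, (NH4)2Ce(NO3)6 oxidation, hydrolysis of the methoxyquinone) was weighed and set aside for that reason. The demand is an oxidant that works near neutral pH and leaves the alkene, the carbinol and B2 alone.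

23 ⇒ 21 (through 22). Two O–CH2 acetal bonds and one O–Si bond are cut. The phenols must stay masked while the chain contains an enone, because a free phenol would add to C2', and the C4' oxygen must be masked during the hydride shift. The gain is that every earlier step runs on ethers stable to base, heat, hydride and peracid. The demand is an unmasking without strong Brønsted acid or base, so that B2 is not enolised and C4' is not ionised.

21 ⇒ 20. The B2–H bond is cut and the B1 carbonyl is traced back to an epoxide. The B2 hydrogen must sit on the chain face, where no external reagent is expected to go, but a hydrogen shifting from B1 within the molecule can. The gain is that B2 becomes a question of alkene face selection and that the ketone appears late. The demand is an epoxide oxygen trans to the chain and a hydride shift that wins over alkyl shift and capture by the C4' oxygen.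

20 ⇒ 19 ⇒ 18. The O–Si bond and the C4'–H bond are cut, so C4' becomes the carbonyl that the key step delivers. The gain is reagent control of C4'. The demand is on the order: reduction after epoxidation (an allylic alcohol would steer the peracid to C2'=C3') and before a ketone exists at B1.

18 ⇒ 17. The two C–O bonds of the epoxide are cut, giving back the ring alkene. The demand is chemoselectivity over the enone alkene and the arene, and attack on the face away from the chain.

17 ⇒ 16. The B3–C5' bond is cut. This is the strategic bond: it divides the molecule into halves of similar size and turns the quaternary stereocentre into the carbinol stereocentre of 14. The demand is a concerted shift and a cis relation between the ether oxygen and the B4 methyl in 16.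

16 ⇒ 15. The C5' methylene is removed from C4'; the enol ether cannot be made by O-alkylation, but it can be made from an ester carbonyl and a titanium methylidene. The gain is that the two halves are joined by an esterification. The demand is a methylenation free of acid and base.

15 ⇒ 9 + 14. The acyl–oxygen bond is cut. The B1–O bond is not touched, so the configuration of 14 passes unchanged into 15.

9 ⇒ 8 ⇒ 5 + 6 (through 7). The ester O–ethyl bond and the C2'=C3' double bond are cut. A stabilised ylide sets the (E) geometry, and the aldehyde partner is made and consumed in one flask.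

5 ⇒ 4 ⇒ 2 (through 3) ⇒ 1. The a2–Cl bond, the a4–C1' bond (C1' and C2' come as one two-carbon unit) and the two O–CH2 bonds are cut. In 2 the position between the oxygens is the most acidic, and in 4 the two open positions are equivalent, so each step has one regiochemical outcome.

14 ⇒ 13. The C1–H bond is cut. Catalyst control sets C1 in both enantiomers of 13, and the cis diastereomer is separated.

13 ⇒ 11 (through 12) ⇒ 10. The B3–CH3 and B4–CH3 bonds are cut, by alkylation and carbonyl transposition of a vinylogous ester.

## Other disconnections considered

Alternative 1: The cut is the a2–a3 bond, so ring A is not taken from an arene but grown last from a four-membered ring. In the forward step the cyclobutenone A1 (chain next to the carbonyl, isopropoxy on the following carbon, hydroxyl and isopropenyl on the fourth) would open thermally to a dienylketene, close between the ketene carbon and the isopropenyl methylene, and tautomerise to the hydroquinone A2.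
- In its favour: every ring A substituent is placed by the order of two additions to a squaric ester, so the oxygen pattern is unambiguous; the ring arrives at the hydroquinone level and needs only a mild oxidation; the step is convergent.
- Against it here: a2 emerges as C–H, so chlorination must be done late on an electron-rich ring next to a trisubstituted alkene. The a5 oxygen arrives as an isopropyl ether, which after oxidation is an alkoxyquinone to be cleaved beside the a2 chloride and an epimerisable B2. The chain must be attached through C1', an allylic carbon, with alpha/gamma and E/Z hazards. All of ring B with B2, B3, B4 and C4' must exist beforehand, so the quaternary-centre problem is untouched.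
- Comparison: on structure, the chosen plan takes ring A ready-made from 1 and introduces chlorine at 5, where the ring is symmetrical. On mechanism, both rest on a thermal pericyclic step, but the chosen one transfers chirality and this one creates none. On step economy, the alternative spends steps on a ring that 1 already contains and still ends with chlorination and dealkylation.
- Alternative 1 is the better plan on one point: oxygen placement and the quinone oxidation level follow from the construction itself, whereas the chosen route relies on a late phenol oxidation (23 to 24).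

Alternative 2: The cut removes the B3–CH3 and B2–CH3 bonds. In the forward step a methyl group would be transferred from copper to B3 of the enone A3 on the face opposite the B4 methyl, and the resulting enolate would be C-methylated at B2 in the same flask to give A4.
- In its favour: two C–C bonds and two stereocentres in one operation; the bias of the B4 methyl is used, not fought (the small methyl goes trans and leaves the allyl group cis); B2 needs no cationic rearrangement; ring B is obtained directly as the ketone.
- Against it here: A3 must be made as a single enantiomer. A β,β-disubstituted, γ-branched enone is a reluctant acceptor, and the usual silyl halide activation gives a silyl enol ether that must be turned back into a metal enolate before alkylation. The face and regiochemical integrity of alkylating a tetrasubstituted enolate beside a new quaternary centre are not assured. The allyl group is only a three-carbon stub: it must be cleaved to an aldehyde and the alkenyl–aryl half added as an organometallic, which creates C4' with little substrate control, while the ketone is masked.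
- Comparison: on structure, ring B is solved first and the chain grown afterwards, whereas the chosen plan joins two halves of similar size and obtains the C4' carbonyl in the same step as B3–C5'. On mechanism, it is intermolecular substrate control against an intramolecular stereospecific shift. On step economy, A4 is reached in fewer steps than 17, but chain extension and C4' control give the lead back.
- Alternative 2 is the equal of the chosen plan in control of B3 and the better one at B2, which it sets without an epoxide and a Lewis acid.

Alternative 3: The cut is C3'–C4'. In the forward step the carbamate A5 would be deprotonated enantioselectively at C4' with an alkyllithium and a chiral diamine, the lithio carbamate would add to boron of the alkenyl boronic ester A6, and the alkenyl group would migrate from boron to C4' with loss of the carbamate to give the boronic ester A7; oxidation of the C–B bond with retention would then give the carbinol.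
- In its favour: C4' is set by the reagent, in either sense, and does not depend on the steric difference between an alkenyl and a neopentyl-type arm on which a ketone reduction relies; the union is convergent and late; no heating is needed.
- Against it here: ring B with B2, B3 and B4 must be complete before the union, so A5 needs its own solution for B3, and two strategic steps are spent where the chosen plan uses one. The ketone must be masked as a dioxolane for the organolithium step and unmasked with acid beside B2 and the allylic alcohol. Lithiation next to a neopentyl-type carbon and ate-complex formation with an α-branched alkenyl boronate are both slow. A7 is an allylic boronate and can undergo a 1,3-boron shift that would scramble C4', C2' and the alkene geometry.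
- Comparison: on structure, both plans are convergent, but in the chosen plan the C3'–C4' bond is already present in 9, so no organometallic union is needed. On mechanism, it is a stereospecific 1,2-metallate shift against a [3,3] shift. On step economy, separate syntheses of A5 and A6 plus two protecting-group operations make it longer.
- Alternative 3 is the better plan for C4' and the equal of the chosen one in convergency.

Key step: step 11

Remark: ring A is treated as the 2-hydroxy-1,4-quinone tautomer; the a6 oxygen is a spectator of the key step and is introduced last, so the aryl group in 16 and 17 is 3-chloro-2,6-bis(methoxymethoxy)-4-methylphenyl, while the bond formed, the absence of ring closure and the carbon skeletons are unchanged.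

## Steps

Step 1
Reactants: 1 orcinol (5-methylbenzene-1,3-diol)
Product: 2 1,3-bis(methoxymethoxy)-5-methylbenzene
Conditions: MOMCl, i-Pr2NEt, CH2Cl2, 0 °C to rt
Reagents that add atoms: chloromethyl methyl ether, COCCl
Why: O-Alkylation of both phenols (Williamson type); the acetal ethers direct the metalation of step 2 and are stable to base, heat, hydride and peracid.

Step 2
Reactants: 2 1,3-bis(methoxymethoxy)-5-methylbenzene
Product: 4 2-[2,6-bis(methoxymethoxy)-4-methylphenyl]ethan-1-ol, via aryllithium 3 (not isolated)
Conditions: n-BuLi, THF, 0 °C to rt; then oxirane, 0 °C to rt; H2O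
Reagents that add atoms: oxirane, C1CO1
Why: Directed ortho-metalation: the position between the two acetal oxygens is doubly coordinated and the most acidic, so lithiation should occur only at the future a4; the aryllithium then opens oxirane by SN2 and brings in C1' and C2'.

Step 3
Reactants: 4 2-[2,6-bis(methoxymethoxy)-4-methylphenyl]ethan-1-ol
Product: 5 2-[3-chloro-2,6-bis(methoxymethoxy)-4-methylphenyl]ethan-1-ol
Conditions: NCS (1.0 equiv), MeCN, 0 °C to rt
Reagents that add atoms: N-chlorosuccinimide, O=C1CCC(=O)N1Cl
Why: Electrophilic aromatic chlorination of an activated arene; the two open positions are equivalent by symmetry (each ortho to the methyl and one oxygen, para to the other oxygen), so monochlorination can give only one isomer, and one equivalent of reagent limits a second substitution.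

Step 4
Reactants: 5 2-[3-chloro-2,6-bis(methoxymethoxy)-4-methylphenyl]ethan-1-ol; 6 ethyl 2-(triphenylphosphoranylidene)propanoate
Product: 8 ethyl (2E)-4-[3-chloro-2,6-bis(methoxymethoxy)-4-methylphenyl]-2-methylbut-2-enoate, via arylacetaldehyde 7 (not isolated)
Conditions: Dess–Martin periodinane, CH2Cl2, 0 °C to rt; then 6, rt
Reagents that add atoms: none
Why: Hypervalent iodine oxidation of the primary alcohol and Wittig olefination in one flask, so the enolisable arylacetaldehyde is trapped as it forms; the stabilised α-methyl ylide should give the (E)-trisubstituted alkene C2'=C3'.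

Step 5
Reactants: 8 ethyl (2E)-4-[3-chloro-2,6-bis(methoxymethoxy)-4-methylphenyl]-2-methylbut-2-enoate
Product: 9 (2E)-4-[3-chloro-2,6-bis(methoxymethoxy)-4-methylphenyl]-2-methylbut-2-enoic acid
Conditions: LiOH, THF/MeOH/H2O, rt; then cold dilute HCl to pH 4
Reagents that add atoms: lithium hydroxide, [Li+].[OH-]
Why: Ester saponification; the alkene should stay in conjugation with the carboxylate because the twisted 2,6-disubstituted aryl ring offers no gain for migration, and the aryl acetals tolerate a brief cold acidification.

Step 6
Reactants: 10 3-ethoxy-2-methylcyclohex-2-en-1-one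
Product: 11 3-ethoxy-2,6-dimethylcyclohex-2-en-1-one (racemic)
Conditions: LiN(i-Pr)2, THF, −78 °C; MeI, −78 to 0 °C
Reagents that add atoms: iodomethane, CI
Why: Kinetic α'-deprotonation of the vinylogous ester and SN2 methylation (first half of the Stork–Danheiser sequence) place the future B4 methyl.

Step 7
Reactants: 11 3-ethoxy-2,6-dimethylcyclohex-2-en-1-one
Product: 13 2,3,4-trimethylcyclohex-2-en-1-one (racemic), via tertiary carbinol 12 (not isolated)
Conditions: MeLi, Et2O, −78 to 0 °C; then 1 M HCl, rt
Reagents that add atoms: methyllithium, [Li]C
Why: 1,2-Addition to the vinylogous ester carbonyl, then acid-induced loss of water and hydrolysis of the enol ether, transposes the carbonyl (Stork–Danheiser) and gives the enone with methyls at the future B2, B3 and B4.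

Step 8
Reactants: 13 2,3,4-trimethylcyclohex-2-en-1-one (racemic)
Product: 14 (1R,4S)-2,3,4-trimethylcyclohex-2-en-1-ol (hydroxyl cis to the C4 methyl)
Conditions: (S)-Me-CBS (20 mol %), BH3·SMe2, THF, −20 °C; MeOH; chromatography on silica
Reagents that add atoms: none
Why: Corey–Bakshi–Shibata reduction: the oxazaborolidine binds the carbonyl with the alkenyl arm as the large group and should deliver hydride to the same face of both enantiomers of 13, the remote C4 methyl having little say; the (4S) half then gives the cis alcohol 14 and the (4R) half the trans diastereomer, which is removed on silica.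

Step 9
Reactants: 9 (2E)-4-[3-chloro-2,6-bis(methoxymethoxy)-4-methylphenyl]-2-methylbut-2-enoic acid; 14 (1R,4S)-2,3,4-trimethylcyclohex-2-en-1-ol
Product: 15 (1R,4S)-2,3,4-trimethylcyclohex-2-en-1-yl (2E)-4-[3-chloro-2,6-bis(methoxymethoxy)-4-methylphenyl]-2-methylbut-2-enoate
Conditions: EDC·HCl, DMAP (cat.), CH2Cl2, 0 °C to rt
Reagents that add atoms: none
Why: Steglich esterification through the O-acylisourea and the acylpyridinium ion; the carbinol C–O bond is not broken, so C1 keeps its configuration, and catalytic DMAP without added amine base limits vinylketene formation from the activated acid.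

Step 10
Reactants: 15 (1R,4S)-2,3,4-trimethylcyclohex-2-en-1-yl (2E)-4-[3-chloro-2,6-bis(methoxymethoxy)-4-methylphenyl]-2-methylbut-2-enoate
Product: 16 (1R,4S)-2,3,4-trimethylcyclohex-2-en-1-yl (3E)-5-[3-chloro-2,6-bis(methoxymethoxy)-4-methylphenyl]-3-methylpenta-1,3-dien-2-yl ether
Conditions: Cp2TiMe2, PhMe/THF, 65 °C, dark; hexane, filtration through basic alumina
Reagents that add atoms: dimethyltitanocene, [CH3-].[CH3-].[Ti+4].c1cc[cH-]c1.c1cc[cH-]c1
Why: Petasis methylenation: Cp2Ti=CH2, formed by loss of methane, adds to the ester carbonyl and the oxatitanacyclobutane collapses to the enol ether; the reagent is neither acidic nor basic, so the allylic C–O bond, the acetals and the (E)-alkene should survive, and conjugated esters are known substrates.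

Step 11
Reactants: 16 (1R,4S)-2,3,4-trimethylcyclohex-2-en-1-yl (3E)-5-[3-chloro-2,6-bis(methoxymethoxy)-4-methylphenyl]-3-methylpenta-1,3-dien-2-yl ether
Product: 17 (3E)-5-[3-chloro-2,6-bis(methoxymethoxy)-4-methylphenyl]-3-methyl-1-[(1S,6S)-1,2,6-trimethylcyclohex-2-en-1-yl]pent-3-en-2-one
Conditions: PhMe (degassed), 140 °C, sealed tube, base-washed glass
Reagents that add atoms: none
Why: Thermal aliphatic Claisen rearrangement, a concerted suprafacial [3,3] shift through the six-atom array C5'=C4'–O–B1–B2=B3: C5' bonds to B3 as the B1–O bond breaks, the oxygen becomes the C4' carbonyl and the ring alkene moves to B1=B2. The closest known reaction type is the rearrangement of allyl vinyl ethers made by titanium methylenation of allylic esters, including cyclohex-2-enyl ethers that build a quaternary carbon at the ring terminus. No ring is closed; the six-membered array exists only in the transition state. The one new stereocentre, B3, is controlled by the B1–O bond: C5' can reach B3 only on the face that carries the oxygen, and because that oxygen is cis to the B4 methyl in 16, the chain arrives cis to the B4 methyl, which is (1S,6S) in 17. Chair-like and boat-like arrays lead to the same configuration at B3 because the migrating terminus C5' is an unsubstituted methylene. The step needs a concerted shift in preference to heterolysis of the allylic C–O bond (recombination or elimination), which the non-polar solvent, base-washed glass and removal of titanium residues should secure, and it needs the (E)-C2'=C3' alkene to survive, which it should because that alkene lies outside the reacting array and has no hydrogen placed for a 1,5-shift. Formation of the conjugated carbonyl makes the shift irreversible.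

Step 12
Reactants: 17 (3E)-5-[3-chloro-2,6-bis(methoxymethoxy)-4-methylphenyl]-3-methyl-1-[(1S,6S)-1,2,6-trimethylcyclohex-2-en-1-yl]pent-3-en-2-one
Product: 18 (3E)-5-[3-chloro-2,6-bis(methoxymethoxy)-4-methylphenyl]-1-[(1S,2R,3S,6S)-2,3-epoxy-1,2,6-trimethylcyclohexyl]-3-methylpent-3-en-2-one (epoxide on B2–B1, oxygen trans to the C5' chain)
Conditions: mCPBA, NaHCO3, CH2Cl2, 0 °C
Reagents that add atoms: 3-chloroperoxybenzoic acid, OOC(=O)c1cccc(Cl)c1
Why: Prilezhaev epoxidation; only the electron-rich ring alkene should react, the enone alkene being deactivated and the arene far slower. In the half-chair with the B4 methyl equatorial the cis chain on B3 is pseudoaxial and shields its own face, so oxygen should be delivered to the face of the B3 methyl.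

Step 13
Reactants: 18 (3E)-5-[3-chloro-2,6-bis(methoxymethoxy)-4-methylphenyl]-1-[(1S,2R,3S,6S)-2,3-epoxy-1,2,6-trimethylcyclohexyl]-3-methylpent-3-en-2-one
Product: 19 (2S,3E)-5-[3-chloro-2,6-bis(methoxymethoxy)-4-methylphenyl]-1-[(1S,2R,3S,6S)-2,3-epoxy-1,2,6-trimethylcyclohexyl]-3-methylpent-3-en-2-ol
Conditions: (R)-Me-CBS, catecholborane, PhMe, −78 °C; MeOH, aq. NaHCO3
Reagents that add atoms: none
Why: Corey–Bakshi–Shibata reduction of an α-methyl enone with the alkenyl arm as the large group and the C5' methylene as the small one; the (R)-catalyst should deliver hydride to the face that gives the (S)-carbinol at C4'. The step is placed after epoxidation, since an allylic alcohol would direct peracid to C2'=C3', and before any ketone exists at B1.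

Step 14
Reactants: 19 (2S,3E)-5-[3-chloro-2,6-bis(methoxymethoxy)-4-methylphenyl]-1-[(1S,2R,3S,6S)-2,3-epoxy-1,2,6-trimethylcyclohexyl]-3-methylpent-3-en-2-ol
Product: 20 tert-butyldimethylsilyl ether of 19 at the C4' oxygen
Conditions: TBSCl, imidazole, DMF, rt
Reagents that add atoms: tert-butyldimethylsilyl chloride, CC(C)(C)[Si](C)(C)Cl
Why: Silylation of the secondary alcohol; the bulky silyl ether lowers the nucleophilicity of the C4' oxygen, which could otherwise capture B2 in a five-membered ring during the next step.

Step 15
Reactants: 20 tert-butyldimethylsilyl ether of 19 at the C4' oxygen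
Product: 21 (2R,3S,4S)-3-[(2S,3E)-2-(tert-butyldimethylsilyloxy)-5-[3-chloro-2,6-bis(methoxymethoxy)-4-methylphenyl]-3-methylpent-3-en-1-yl]-2,3,4-trimethylcyclohexan-1-one
Conditions: BF3·OEt2 (0.5 equiv), CH2Cl2, −78 °C; Et3N, aq. NaHCO3
Reagents that add atoms: none
Why: Meinwald rearrangement: the Lewis acid opens the epoxide at the tertiary carbon B2, and the B1 hydrogen, which lies on the chain face anti to the breaking C–O bond, shifts to B2 as the B1 carbonyl forms. The B2 hydrogen therefore ends on the chain face and the B2 methyl cis to the B3 methyl, which is (R) at B2; low temperature and a basic quench keep the new α-stereocentre from enolising.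

Step 16
Reactants: 21 (2R,3S,4S)-3-[(2S,3E)-2-(tert-butyldimethylsilyloxy)-5-[3-chloro-2,6-bis(methoxymethoxy)-4-methylphenyl]-3-methylpent-3-en-1-yl]-2,3,4-trimethylcyclohexan-1-one
Product: 23 4-chloro-2-[(2E,4S)-4-hydroxy-3-methyl-5-[(1S,2R,6S)-1,2,6-trimethyl-3-oxocyclohexyl]pent-2-en-1-yl]-5-methylbenzene-1,3-diol, via bis(trimethylsilyl) ether 22 (not isolated)
Conditions: TMSOTf, 2,2'-bipyridyl, CH2Cl2, 0 °C to rt; then HF·pyridine, THF, 0 °C to rt; pH 7 buffer
Reagents that add atoms: none
Why: Silyl triflate/bipyridyl acetal exchange turns aryl methoxymethyl ethers into aryl trimethylsilyl ethers without free Brønsted acid, and buffered fluoride then cleaves all three O–Si bonds. No strong acid or base is met, so B2 and C4' should keep their configuration, and the phenols appear only now, when the chain no longer holds a Michael acceptor.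

Step 17
Reactants: 23 4-chloro-2-[(2E,4S)-4-hydroxy-3-methyl-5-[(1S,2R,6S)-1,2,6-trimethyl-3-oxocyclohexyl]pent-2-en-1-yl]-5-methylbenzene-1,3-diol
Product: 24 2-chloro-5-hydroxy-6-[(2E,4S)-4-hydroxy-3-methyl-5-[(1S,2R,6S)-1,2,6-trimethyl-3-oxocyclohexyl]pent-2-en-1-yl]-3-methylcyclohexa-2,5-diene-1,4-dione (CNP0469571.4)
Conditions: (KSO3)2NO, KH2PO4, acetone/H2O, 0 °C to rt; extraction at pH 3–4
Reagents that add atoms: potassium nitrosodisulfonate, [K+].[K+].[O-]S(=O)(=O)N([O])S(=O)(=O)[O-]
Why: Teuber oxidation: the phenoxyl radical of the a3 hydroxyl is trapped by a second nitrosodisulfonate at the free para carbon a6, and loss of imidodisulfonate gives the p-quinone with the a5 hydroxyl intact. Attack at a6 from the a5 oxygen would give only the tautomer of the same compound, so the single open position leaves no regiochemical choice, and the buffered medium spares B2 and the allylic alcohol.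

## Compound list

1 | orcinol (5-methylbenzene-1,3-diol) | Cc1cc(O)cc(O)c1 | starting material
2 | 1,3-bis(methoxymethoxy)-5-methylbenzene | Cc1cc(OCOC)cc(OCOC)c1 | intermediate
3 | [2,6-bis(methoxymethoxy)-4-methylphenyl]lithium | [Li]c1c(OCOC)cc(C)cc1OCOC | intermediate
4 | 2-[2,6-bis(methoxymethoxy)-4-methylphenyl]ethan-1-ol | OCCc1c(OCOC)cc(C)cc1OCOC | intermediate
5 | 2-[3-chloro-2,6-bis(methoxymethoxy)-4-methylphenyl]ethan-1-ol | OCCc1c(OCOC)c(Cl)c(C)cc1OCOC | intermediate
6 | ethyl 2-(triphenylphosphoranylidene)propanoate | CCOC(=O)C(C)=P(c1ccccc1)(c1ccccc1)c1ccccc1 | starting material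
7 | 2-[3-chloro-2,6-bis(methoxymethoxy)-4-methylphenyl]acetaldehyde | O=CCc1c(OCOC)c(Cl)c(C)cc1OCOC | intermediate
8 | ethyl (2E)-4-[3-chloro-2,6-bis(methoxymethoxy)-4-methylphenyl]-2-methylbut-2-enoate | CCOC(=O)/C(C)=C/Cc1c(OCOC)c(Cl)c(C)cc1OCOC | intermediate
9 | (2E)-4-[3-chloro-2,6-bis(methoxymethoxy)-4-methylphenyl]-2-methylbut-2-enoic acid | OC(=O)/C(C)=C/Cc1c(OCOC)c(Cl)c(C)cc1OCOC | intermediate
10 | 3-ethoxy-2-methylcyclohex-2-en-1-one | CCOC1=C(C)C(=O)CCC1 | starting material
11 | 3-ethoxy-2,6-dimethylcyclohex-2-en-1-one (racemic) | CCOC1=C(C)C(=O)C(C)CC1 | intermediate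
12 | 3-ethoxy-1,2,6-trimethylcyclohex-2-en-1-ol (racemic, both diastereomers) | CCOC1=C(C)C(C)(O)C(C)CC1 | intermediate
13 | 2,3,4-trimethylcyclohex-2-en-1-one (racemic) | CC1CCC(=O)C(C)=C1C | intermediate
14 | (1R,4S)-2,3,4-trimethylcyclohex-2-en-1-ol | O[C@@H]1CC[C@H](C)C(C)=C1C | intermediate
15 | (1R,4S)-2,3,4-trimethylcyclohex-2-en-1-yl (2E)-4-[3-chloro-2,6-bis(methoxymethoxy)-4-methylphenyl]-2-methylbut-2-enoate | O=C(O[C@@H]1CC[C@H](C)C(C)=C1C)/C(C)=C/Cc1c(OCOC)c(Cl)c(C)cc1OCOC | intermediate
16 | (1R,4S)-2,3,4-trimethylcyclohex-2-en-1-yl (3E)-5-[3-chloro-2,6-bis(methoxymethoxy)-4-methylphenyl]-3-methylpenta-1,3-dien-2-yl ether | C=C(O[C@@H]1CC[C@H](C)C(C)=C1C)/C(C)=C/Cc1c(OCOC)c(Cl)c(C)cc1OCOC | intermediate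
17 | (3E)-5-[3-chloro-2,6-bis(methoxymethoxy)-4-methylphenyl]-3-methyl-1-[(1S,6S)-1,2,6-trimethylcyclohex-2-en-1-yl]pent-3-en-2-one | O=C(C[C@@]2(C)[C@@H](C)CCC=C2C)/C(C)=C/Cc1c(OCOC)c(Cl)c(C)cc1OCOC | intermediate
18 | (3E)-5-[3-chloro-2,6-bis(methoxymethoxy)-4-methylphenyl]-1-[(1S,2R,3S,6S)-2,3-epoxy-1,2,6-trimethylcyclohexyl]-3-methylpent-3-en-2-one (epoxide oxygen trans to the chain) | O=C(C[C@@]2(C)[C@@H](C)CC[C@@H]3O[C@]23C)/C(C)=C/Cc1c(OCOC)c(Cl)c(C)cc1OCOC | intermediate
19 | (2S,3E)-5-[3-chloro-2,6-bis(methoxymethoxy)-4-methylphenyl]-1-[(1S,2R,3S,6S)-2,3-epoxy-1,2,6-trimethylcyclohexyl]-3-methylpent-3-en-2-ol | O[C@@H](C[C@@]2(C)[C@@H](C)CC[C@@H]3O[C@]23C)/C(C)=C/Cc1c(OCOC)c(Cl)c(C)cc1OCOC | intermediate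
20 | tert-butyldimethylsilyl ether of 19 at the C4' oxygen | CC(C)(C)[Si](C)(C)O[C@@H](C[C@@]2(C)[C@@H](C)CC[C@@H]3O[C@]23C)/C(C)=C/Cc1c(OCOC)c(Cl)c(C)cc1OCOC | intermediate
21 | (2R,3S,4S)-3-[(2S,3E)-2-(tert-butyldimethylsilyloxy)-5-[3-chloro-2,6-bis(methoxymethoxy)-4-methylphenyl]-3-methylpent-3-en-1-yl]-2,3,4-trimethylcyclohexan-1-one | CC(C)(C)[Si](C)(C)O[C@@H](C[C@@]2(C)[C@@H](C)CCC(=O)[C@@H]2C)/C(C)=C/Cc1c(OCOC)c(Cl)c(C)cc1OCOC | intermediate
22 | (2R,3S,4S)-3-[(2S,3E)-2-(tert-butyldimethylsilyloxy)-5-[3-chloro-4-methyl-2,6-bis(trimethylsilyloxy)phenyl]-3-methylpent-3-en-1-yl]-2,3,4-trimethylcyclohexan-1-one | CC(C)(C)[Si](C)(C)O[C@@H](C[C@@]2(C)[C@@H](C)CCC(=O)[C@@H]2C)/C(C)=C/Cc1c(O[Si](C)(C)C)c(Cl)c(C)cc1O[Si](C)(C)C | intermediate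
23 | 4-chloro-2-[(2E,4S)-4-hydroxy-3-methyl-5-[(1S,2R,6S)-1,2,6-trimethyl-3-oxocyclohexyl]pent-2-en-1-yl]-5-methylbenzene-1,3-diol | O[C@@H](C[C@@]2(C)[C@@H](C)CCC(=O)[C@@H]2C)/C(C)=C/Cc1c(O)c(Cl)c(C)cc1O | intermediate
24 | 2-chloro-5-hydroxy-6-[(2E,4S)-4-hydroxy-3-methyl-5-[(1S,2R,6S)-1,2,6-trimethyl-3-oxocyclohexyl]pent-2-en-1-yl]-3-methylcyclohexa-2,5-diene-1,4-dione | CC1=C(Cl)C(=O)C(C/C=C(\C)[C@@H](O)C[C@@]2(C)[C@@H](C)CCC(=O)[C@@H]2C)=C(O)C1=O | target

## Step count and least certain steps

Total: 17 steps. Longest linear sequence: 14 steps (1 to 24 through steps 1–5 and 9–17); the ring B branch (10 to 14) is 3 steps.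

Step 11 (key step). The likely failure is heterolysis of the allylic B1–O bond competing with the concerted shift, because the shift must build a quaternary carbon at a fully substituted alkene terminus and may be slow. That would lead to elimination to a cyclohexadiene or to recombination without transfer of chirality; acid traces would also hydrolyse the enol ether. The fallback is a Carroll rearrangement, which forms the same B3–C5' bond from an ester enol and also bypasses step 10. It sets out from 9 and 14. Acid 9 is condensed with Meldrum's acid (EDC·HCl, DMAP) to the acyl Meldrum's acid 5-[(2E)-4-aryl-1-hydroxy-2-methylbut-2-enylidene]-2,2-dimethyl-1,3-dioxane-4,6-dione F1. Heating F1 with 14 in toluene gives the β-keto ester (1R,4S)-2,3,4-trimethylcyclohex-2-en-1-yl (4E)-6-aryl-4-methyl-3-oxohex-4-enoate F2. The [3,3] shift of its enol (thermal, or at lower temperature as the dianion formed with LiN(i-Pr)2), followed by loss of carbon dioxide, comes back to the route at 17.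

Step 12. The likely failure is poor facial discrimination: a second half-chair with the B3 methyl pseudoaxial would expose the chain face, and part of the oxidant would then add cis to the chain. The fallback makes the other epoxide useful. It sets out from 17 and carries the chain-face epoxide (oxygen cis to the chain) F3 through the same reduction and silylation as in steps 13 and 14, giving the epoxy alcohol F4 and its tert-butyldimethylsilyl ether F5. Base-induced isomerisation of F5 with Et2Al(tmp) (diethylaluminium 2,2,6,6-tetramethylpiperidide) gives the exocyclic allylic alcohol with the B1 hydroxyl cis to the chain, F6. Hydroxyl-directed hydrogenation with [Ir(cod)(PCy3)(py)]PF6 adds hydrogen to B2 on the hydroxyl face, which is the chain face, and gives the saturated alcohol F7. Dess–Martin oxidation of F7 comes back to the route at 21, so both epoxides converge.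

Step 15. The likely failure is diversion of the B2 cation: shift of the B3 methyl or of a ring bond (ring contraction) in place of hydride, capture by the C4' oxygen with loss of silyl to give a tetrahydrofuran, or loss of an aryl acetal to the Lewis acid. The fallback avoids a cation. It sets out from 20. Isomerisation with Et2Al(tmp) gives the exocyclic allylic alcohol with the B1 hydroxyl trans to the chain, F8. Mitsunobu inversion (4-nitrobenzoic acid, PPh3, diisopropyl azodicarboxylate) gives the 4-nitrobenzoate with the B1 oxygen cis to the chain, F9, and methanolysis (K2CO3, MeOH) gives the allylic alcohol F6. Directed hydrogenation as above then gives the saturated alcohol F7, and Dess–Martin oxidation comes back to the route at 21.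

Step 16. The likely failures are incomplete acetal exchange at the hindered a3 oxygen, ionisation of the allylic C4'–O bond or enolisation towards B2 under silyl triflate, and addition of a free phenol to the chain alkene once three hydroxyls are liberated together. The fallback changes the order so that the quinone is formed before C4' is unmasked. It sets out from 21. The exchange is stopped with water after the bipyridyl stage, which gives the resorcinol still silylated at C4', F10. Oxidation with (KSO3)2NO as in step 17 gives the hydroxyquinone silyl ether F11, and HF·pyridine then removes the last silyl group and comes back to the route at 24.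

## Further compounds

F1 | step 11 | 5-[(2E)-4-[3-chloro-2,6-bis(methoxymethoxy)-4-methylphenyl]-1-hydroxy-2-methylbut-2-enylidene]-2,2-dimethyl-1,3-dioxane-4,6-dione | CC1(C)OC(=O)C(=C(O)/C(C)=C/Cc2c(OCOC)c(Cl)c(C)cc2OCOC)C(=O)O1
F2 | step 11 | (1R,4S)-2,3,4-trimethylcyclohex-2-en-1-yl (4E)-6-[3-chloro-2,6-bis(methoxymethoxy)-4-methylphenyl]-4-methyl-3-oxohex-4-enoate | O=C(CC(=O)/C(C)=C/Cc1c(OCOC)c(Cl)c(C)cc1OCOC)O[C@@H]1CC[C@H](C)C(C)=C1C
F3 | step 12 | (3E)-5-[3-chloro-2,6-bis(methoxymethoxy)-4-methylphenyl]-1-[(1S,2S,3R,6S)-2,3-epoxy-1,2,6-trimethylcyclohexyl]-3-methylpent-3-en-2-one (epoxide oxygen cis to the chain) | O=C(C[C@@]2(C)[C@@H](C)CC[C@H]3O[C@@]23C)/C(C)=C/Cc1c(OCOC)c(Cl)c(C)cc1OCOC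
F4 | step 12 | (2S,3E)-alcohol from F3 (C4' carbinol, epoxide oxygen cis to the chain) | O[C@@H](C[C@@]2(C)[C@@H](C)CC[C@H]3O[C@@]23C)/C(C)=C/Cc1c(OCOC)c(Cl)c(C)cc1OCOC
F5 | step 12 | tert-butyldimethylsilyl ether of F4 | CC(C)(C)[Si](C)(C)O[C@@H](C[C@@]2(C)[C@@H](C)CC[C@H]3O[C@@]23C)/C(C)=C/Cc1c(OCOC)c(Cl)c(C)cc1OCOC
F6 | step 12 | ring B allylic alcohol: B1 hydroxyl cis to the chain, exocyclic methylene on B2, C4' silyl ether | CC(C)(C)[Si](C)(C)O[C@@H](C[C@@]2(C)[C@@H](C)CC[C@@H](O)C2=C)/C(C)=C/Cc1c(OCOC)c(Cl)c(C)cc1OCOC
F7 | step 12 | ring B alcohol: B1 hydroxyl cis to the chain, B2 (R) methyl trans to the chain, C4' silyl ether | CC(C)(C)[Si](C)(C)O[C@@H](C[C@@]2(C)[C@@H](C)CC[C@@H](O)[C@@H]2C)/C(C)=C/Cc1c(OCOC)c(Cl)c(C)cc1OCOC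
F8 | step 15 | ring B allylic alcohol: B1 hydroxyl trans to the chain, exocyclic methylene on B2, C4' silyl ether | CC(C)(C)[Si](C)(C)O[C@@H](C[C@@]2(C)[C@@H](C)CC[C@H](O)C2=C)/C(C)=C/Cc1c(OCOC)c(Cl)c(C)cc1OCOC
F9 | step 15 | 4-nitrobenzoate of the B1 alcohol, oxygen cis to the chain, exocyclic methylene on B2 | CC(C)(C)[Si](C)(C)O[C@@H](C[C@@]2(C)[C@@H](C)CC[C@@H](OC(=O)c3ccc(cc3)[N+](=O)[O-])C2=C)/C(C)=C/Cc1c(OCOC)c(Cl)c(C)cc1OCOC
F10 | step 16 | (2R,3S,4S)-3-[(2S,3E)-2-(tert-butyldimethylsilyloxy)-5-(3-chloro-2,6-dihydroxy-4-methylphenyl)-3-methylpent-3-en-1-yl]-2,3,4-trimethylcyclohexan-1-one | CC(C)(C)[Si](C)(C)O[C@@H](C[C@@]2(C)[C@@H](C)CCC(=O)[C@@H]2C)/C(C)=C/Cc1c(O)c(Cl)c(C)cc1O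
F11 | step 16 | C4' tert-butyldimethylsilyl ether of 24 | CC1=C(Cl)C(=O)C(C/C=C(\C)[C@@H](O[Si](C)(C)C(C)(C)C)C[C@@]2(C)[C@@H](C)CCC(=O)[C@@H]2C)=C(O)C1=O
A1 | alternative 1 | 4-hydroxy-3-isopropoxy-4-(prop-1-en-2-yl)cyclobut-2-en-1-one carrying the protected side chain on C2 | CC(=C)C1(O)C(OC(C)C)=C(C/C=C(\C)[C@@H](O[Si](C)(C)C(C)(C)C)C[C@@]2(C)[C@@H](C)CCC3(OCCO3)[C@@H]2C)C1=O
A2 | alternative 1 | 3-isopropoxy-5-methylhydroquinone carrying the protected side chain between the isopropoxy group and a hydroxyl group | Cc1cc(O)c(C/C=C(\C)[C@@H](O[Si](C)(C)C(C)(C)C)C[C@@]2(C)[C@@H](C)CCC3(OCCO3)[C@@H]2C)c(OC(C)C)c1O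
A3 | alternative 2 | (S)-3-allyl-4-methylcyclohex-2-en-1-one | C=CCC1=CC(=O)CC[C@@H]1C
A4 | alternative 2 | (2R,3S,4S)-3-allyl-2,3,4-trimethylcyclohexan-1-one | C=CC[C@@]1(C)[C@@H](C)CCC(=O)[C@@H]1C
A5 | alternative 3 | N,N-diisopropylcarbamate of the C4' primary alcohol (C5'–C4' two-carbon arm on B3), ring B ketone as ethylene ketal | CC(C)N(C(C)C)C(=O)OCC[C@@]1(C)[C@@H](C)CCC2(OCCO2)[C@@H]1C
A6 | alternative 3 | 2-[(2Z)-4-(3-chloro-2,5,6-trimethoxy-4-methylphenyl)but-2-en-2-yl]-4,4,5,5-tetramethyl-1,3,2-dioxaborolane (boron trans to C1') | B1(OC(C)(C)C(C)(C)O1)/C(C)=C/Cc1c(OC)c(Cl)c(C)c(OC)c1OC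
A7 | alternative 3 | C4' pinacol boronate of the protected skeleton (arene as trimethyl ether, ring B ketone as dioxolane) | COc1c(C)c(Cl)c(OC)c(C/C=C(\C)[C@@H](B3OC(C)(C)C(C)(C)O3)C[C@@]2(C)[C@@H](C)CCC4(OCCO4)[C@@H]2C)c1OC
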